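Sunday's flask got 20 mM of starting material and 100 µM of free catalyst under held gas, and I wanted its state at 4.0 min.

all flasks: gas 2.3 mM (held); free catalyst 100 µM

| flask | starting material | remark | time |
|---|---|---|---|
| Sunday's | 20 mM | the very flask that is asked about, followed so far |  |
| Friday's | 40 mM | run made earlier |  |
| flask | 20 mM |  | 4.0 min |

Sunday's run (percent of the starting material charged)

| time / s | uncatalysed product / % | intermediate / % | target / % | starting material / % |
|---|---|---|---|---|
| 10.0 | 8 | 17 | 1 | 73 |
| 20.0 | 17 | 22 | 4 | 62 |
| 30.0 | 20 | 24 | 5 | 49 |
| 40.0 | 28 | 22 | 6 | 46 |

Friday's run (percent of the starting material charged)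

| time / min | uncatalysed product / % | intermediate / % | target / % | starting material / % |
|---|---|---|---|---|
| 1.00 | 34 | 26 | 6 | 35 |
| 2.00 | 49 | 27 | 6 | 20 |
| 3.00 | 61 | 22 | 6 | 8 |
| 4.00 | 65 | 21 | 7 | 6 |

(each reading ± 1.5 percentage points)

* the species in which most of what was charged as starting material, at 4.0 min sits (target / intermediate / starting material / uncatalysed product)
* the largest share itself, whichever of these holds it, in percent of the starting material charged

- the analysis behind the earlier runs scatters by 1.5 percentage points, standard deviation
- at the start none of the gas is in solution

One thing did not fit. At 40.0 s Sunday's flask still held 46% of its starting material, yet intermediate plus target went from 29.0% at 30.0 s to 28.0% at that reading. Uncatalysed product gained 8 percentage points over the same interval. In these readings of Sunday's flask, intermediate plus target gained nothing beyond the scatter of 1.5 points, while uncatalysed product ran on, apparently pseudo-first-order. Friday's flask, with 40 mM, read about the same level, 28.0% at 4.00 min, and I took that reading as the plateau.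

I therefore joined two ends. One end is the plateau, seen early in Sunday's readings. The other end concerns the pool, starting material plus uncatalysed product. Friday's readings at 4.00 min put 8.45% of that pool as starting material; this is the unspent fraction s, the part of the pool not yet converted at a given time. Carried to Sunday's flask, the plateau and s gave me 65.9% uncatalysed product, more than the plateau.

The forecast said uncatalysed product at 65.5%, since “percentages should not depend on the charge”.

Sunday's flask gave uncatalysed product at 66.5%.

    starting material + free catalyst ⇌ free catalyst + intermediate (K = 0.770, k = 280 M⁻¹ s⁻¹)
    reagent + free catalyst + intermediate → free catalyst + target (k = 50000 M⁻² s⁻¹)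
    starting material + reagent → uncatalysed product (k = 5.50 M⁻¹ s⁻¹)
    free catalyst → spent catalyst (k = 0.0300 s⁻¹)
    gas ⇌ reagent, rate k5*(csat - [reagent]) (kL = 0.540 s⁻¹)

At 4.00 min Sunday's flask was not quite at rest. My s had put 6.08% starting material in its pool, and the flask held 4.02%. By 40.0 min the flask's starting material stood at 0% and its uncatalysed product at 70.5%, while intermediate stayed at 22.7% and target at 6.80%.

A neighbour of Sunday's flask, the same but with 0.040 mM of free catalyst, held 18.6% as intermediate plus target at the asked time, so s gave 74.5% uncatalysed product and 6.88% starting material. That flask gave 76.9% and 4.50%.

Readings and results were generated by integration for substances that don't exist, and the scatter is random.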